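The route rests on cutting the C2–C3 bond of ring C. C2 is the only sp3 carbon that is both bonded to O1 and benzylic to the electron-rich ring B, and it ends the chain C3–C4–C4a–C8a–O1–C2, so a carbenoid at C3 can reach its C–H bonds through a six-membered transition state. One enantioselective rhodium-carbenoid C–H insertion therefore forms C2–C3, closes ring C and sets the 2S centre. Its precursor is a ring A diazomethyl ketone carrying the ring B benzyl group on O1, the prenyl group on C8 and silyl ethers on O5, O7 and O4', which are removed together in a final buffered fluoride step.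

Key step: step 12

Structure check: the target is a (2S)-flavanone (at C2: O1 > C1' > C3 > H). Ring A carries 5-OH, 7-OH and 8-prenyl; ring B carries 2'-OMe, 4'-OH and 5'-(2-methylbut-3-en-2-yl).

Precursor design: O5 and O7 are TIPS ethers and O4' is a TBS ether.
- The three groups are put on once and never exchanged.
- The O5 group has no C–H bond alpha to oxygen and a crowded, weakly basic oxygen, so it offers the carbenoid neither an insertion site nor an ylide partner.
- All three leave under buffered fluoride. This avoids base, which would open ring C to the chalcone and scramble C2, and strong acid, which would cyclise the prenyl-type groups onto neighbouring phenols.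

The enantiomer of Rh2(PTTL)4 is chosen to give the 2S sense in step 12; the first run shows which one is needed, and the conditions are the same for either.

Step 1
Reactants: 1 phloroglucinol
Product: 2 3,5-bis(triisopropylsilyloxy)phenol
Conditions: TIPSCl (2.0 equiv), imidazole, DMF, 0 °C → rt
Reagents that add atoms: triisopropylsilyl chloride, CC(C)[Si](Cl)(C(C)C)C(C)C
Why: Imidazole-promoted silylation of phenols; with two equivalents of the bulky chloride the symmetric triol should give mainly the bis-ether, which is separated by chromatography from the recyclable mono- and tris-ethers.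

Step 2
Reactants: 2 3,5-bis(triisopropylsilyloxy)phenol; 3 3-chloro-3-methylbut-1-yne
Product: 4 1-[(2-methylbut-3-yn-2-yl)oxy]-3,5-bis(triisopropylsilyloxy)benzene
Conditions: DBU, CuCl2·2H2O (cat.), MeCN, 0 °C
Reagents that add atoms: none
Why: Copper-catalysed propargylic etherification (the copper acetylide ionises the tertiary chloride and the phenoxide adds at the tertiary carbon) makes the hindered aryl 1,1-dimethylpropargyl ether at 0 °C, where DBU leaves the aryl TIPS ethers alone.

Step 3
Reactants: 4 1-[(2-methylbut-3-yn-2-yl)oxy]-3,5-bis(triisopropylsilyloxy)benzene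
Product: 6 2-(3-methylbut-2-en-1-yl)-3,5-bis(triisopropylsilyloxy)phenol, via 1,1-dimethylallyl aryl ether 5 (not isolated)
Conditions: H2 (1 atm), Pd/CaCO3 poisoned with Pb(OAc)2 (Lindlar catalyst), quinoline, toluene, rt; filter; then 110 °C
Reagents that add atoms: none
Why: Lindlar semihydrogenation stops at the terminal alkene 5, whose aromatic Claisen rearrangement ([3,3]-sigmatropic shift with allylic inversion, eased by the gem-dimethyl group) delivers a normal prenyl group to either of the two equivalent ortho positions and so gives a single phenol.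

Step 4
Reactants: 6 2-(3-methylbut-2-en-1-yl)-3,5-bis(triisopropylsilyloxy)phenol
Product: 7 2-hydroxy-3-(3-methylbut-2-en-1-yl)-4,6-bis(triisopropylsilyloxy)benzaldehyde
Conditions: MgCl2, Et3N, (CH2O)n, MeCN, reflux
Reagents that add atoms: paraformaldehyde (reacts as formaldehyde), C=O
Why: Magnesium-mediated ortho-formylation (Casnati–Skattebøl): the magnesium phenoxide delivers formaldehyde only to the one free ortho position, and a second formaldehyde oxidises the benzylic alkoxide by hydride transfer, all under basic conditions that spare the silyl ethers and the prenyl group.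

Step 5
Reactants: 8 4-hydroxy-2-methoxybenzaldehyde; 9 prenyl bromide (1-bromo-3-methylbut-2-ene)
Product: 10 2-methoxy-4-[(3-methylbut-2-en-1-yl)oxy]benzaldehyde
Conditions: K2CO3, acetone, reflux
Reagents that add atoms: none
Why: Williamson ether synthesis: the phenoxide, made acidic by the para formyl group, displaces the primary allylic bromide by SN2.

Step 6
Reactants: 10 2-methoxy-4-[(3-methylbut-2-en-1-yl)oxy]benzaldehyde
Product: 11 4-hydroxy-2-methoxy-5-(2-methylbut-3-en-2-yl)benzaldehyde
Conditions: PhNEt2, 200 °C (sealed tube, argon)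
Reagents that add atoms: none
Why: Aromatic Claisen rearrangement: the [3,3] shift with allylic inversion should place the 2-methylbut-3-en-2-yl group on C5, the ortho position that is para to the methoxy donor and not crowded by it, the para position being blocked by the formyl group, while the amine solvent suppresses acid-catalysed ring closure of the new ortho-allylphenol.

Step 7
Reactants: 11 4-hydroxy-2-methoxy-5-(2-methylbut-3-en-2-yl)benzaldehyde
Product: 12 4-(tert-butyldimethylsilyloxy)-2-methoxy-5-(2-methylbut-3-en-2-yl)benzaldehyde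
Conditions: TBSCl, imidazole, DMF, rt
Reagents that add atoms: tert-butyldimethylsilyl chloride, CC(C)(C)[Si](C)(C)Cl
Why: Standard silylation of a phenol; the acidic para-formyl phenol should react despite the neighbouring quaternary carbon, which in turn shields the silyl ether in later steps.

Step 8
Reactants: 12 4-(tert-butyldimethylsilyloxy)-2-methoxy-5-(2-methylbut-3-en-2-yl)benzaldehyde
Product: 13 [4-(tert-butyldimethylsilyloxy)-2-methoxy-5-(2-methylbut-3-en-2-yl)phenyl]methanol
Conditions: NaBH4, MeOH/THF, 0 °C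
Reagents that add atoms: none
Why: Borohydride reduction of the aldehyde is fast at 0 °C and leaves the aryl silyl ether and the vinyl group untouched.

Step 9
Reactants: 7 2-hydroxy-3-(3-methylbut-2-en-1-yl)-4,6-bis(triisopropylsilyloxy)benzaldehyde; 13 [4-(tert-butyldimethylsilyloxy)-2-methoxy-5-(2-methylbut-3-en-2-yl)phenyl]methanol
Product: 14 2-{[4-(tert-butyldimethylsilyloxy)-2-methoxy-5-(2-methylbut-3-en-2-yl)phenyl]methoxy}-3-(3-methylbut-2-en-1-yl)-4,6-bis(triisopropylsilyloxy)benzaldehyde
Conditions: PPh3, DIAD, THF, 0 °C → rt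
Reagents that add atoms: none
Why: Mitsunobu etherification: the hydrogen-bonded, acidic salicylaldehyde OH of 7 displaces the oxyphosphonium derived from the primary benzylic alcohol 13 under neutral conditions, which avoids an unstable electron-rich benzyl halide and leaves every silyl ether in place.

Step 10
Reactants: 14 the ring A aldehyde bearing the ring B benzyl ether
Product: 15 2-{[4-(tert-butyldimethylsilyloxy)-2-methoxy-5-(2-methylbut-3-en-2-yl)phenyl]methoxy}-3-(3-methylbut-2-en-1-yl)-4,6-bis(triisopropylsilyloxy)benzoic acid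
Conditions: NaClO2, NaH2PO4, 2-methyl-2-butene (large excess), t-BuOH/THF/H2O, 0 °C → rt
Reagents that add atoms: sodium chlorite, [Na+].[O-]Cl=O
Why: Pinnick (Lindgren) oxidation: chlorous acid adds to the aldehyde and fragments to the acid, the excess 2-methyl-2-butene removes HOCl before it can attack the prenyl groups or the electron-rich rings, and the phosphate buffer is too weak an acid to cleave the benzylic ether or the silyl ethers.

Step 11
Reactants: 15 the ring A benzoic acid (used without storage)
Product: 17 2-diazo-1-{2-{[4-(tert-butyldimethylsilyloxy)-2-methoxy-5-(2-methylbut-3-en-2-yl)phenyl]methoxy}-3-(3-methylbut-2-en-1-yl)-4,6-bis(triisopropylsilyloxy)phenyl}ethan-1-one, via acid chloride 16 (not isolated)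
Conditions: 1-chloro-N,N,2-trimethylprop-1-en-1-amine, CH2Cl2, 0 °C → rt; then CH2N2 (excess), Et2O, 0 °C
Reagents that add atoms: diazomethane, C=[N+]=[N-] (the chlorine of 16 comes from 1-chloro-N,N,2-trimethylprop-1-en-1-amine, CC(C)=C(Cl)N(C)C, and is lost again)
Why: The α-chloroenamine turns the acid into acid chloride 16 without releasing HCl, so the acid-labile dialkoxybenzyl ether and the silyl ethers survive, and acylation of diazomethane (first stage of the Arndt–Eistert sequence) gives the diazomethyl ketone, the excess diazomethane taking up the HCl as chloromethane.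

Step 12
Reactants: 17 the ring A diazomethyl ketone
Product: 18 (2S)-2-[4-(tert-butyldimethylsilyloxy)-2-methoxy-5-(2-methylbut-3-en-2-yl)phenyl]-8-(3-methylbut-2-en-1-yl)-5,7-bis(triisopropylsilyloxy)-2,3-dihydro-4H-chromen-4-one
Conditions: Rh2(PTTL)4 (dirhodium tetrakis[N-phthaloyl-tert-leucinate], 2 mol %; the enantiomer that delivers the (2S)-flavanone), toluene, 0 °C → rt, slow addition of 17 at high dilution
Reagents that add atoms: none
Why: The divalent rhodium dimer expels N2 from 17 to give an electrophilic acyl carbenoid, whose carbon takes up one of the two enantiotopic C–H bonds of the O1–CH2–aryl group in a concerted, asynchronous three-centre insertion (hydride-like C–H donation with simultaneous C–C bond formation) that creates C2–C3. The closest known reaction type is the dirhodium-carboxylate-catalysed intramolecular C–H insertion of ortho-alkoxyaryl diazomethyl ketones next to the ether oxygen, which gives chroman-4-ones. Ring C closes as a six-membered ring by 1,6-insertion through a chair-like transition state made of the carbenoid carbon, C4, C4a, C8a, O1 and C2, with ring B pseudo-equatorial. The one new stereocentre, C2, is set by the catalyst, whose phthalimido walls around the rhodium face distinguish the two enantiotopic benzylic hydrogens. The step needs chemoselectivity for C–H insertion over attack of O1 on the carbenoid (oxonium ylide, then 1,2-benzyl shift to a 2-benzylbenzofuran-3-one); this is favoured by the doubly activated, hydridic C2–H bonds (alpha to O1 and benzylic to the 2,4-dioxygenated ring B), by the bulky ligand wall, slow addition and low temperature, and by the lack of any other partner within reach, since O5 carries a crowded silyl group without alpha C–H bonds, the C8 prenyl CH2 cannot reach C3 across the meta positions, and both alkenes are too remote for cyclopropanation.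

Step 13
Reactants: 18 the (2S)-flavanone tris-silyl ether
Product: 19 (2S)-5,7-dihydroxy-2-[4-hydroxy-2-methoxy-5-(2-methylbut-3-en-2-yl)phenyl]-8-(3-methylbut-2-en-1-yl)-2,3-dihydro-4H-chromen-4-one (CNP0308136.1)
Conditions: TBAF, AcOH (1:1, excess), THF, 0 °C → rt
Reagents that add atoms: none
Why: Fluoride-mediated desilylation: fluoride attacks silicon and expels the three aryloxy groups while acetic acid protonates each phenoxide at once, so no base is present to open ring C by retro-oxa-Michael reaction and scramble C2, and no strong acid to cyclise either prenyl-type group onto a neighbouring phenol.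

Compound list
1 | phloroglucinol (benzene-1,3,5-triol) | Oc1cc(O)cc(O)c1 | starting material
2 | 3,5-bis(triisopropylsilyloxy)phenol | Oc1cc(O[Si](C(C)C)(C(C)C)C(C)C)cc(O[Si](C(C)C)(C(C)C)C(C)C)c1 | intermediate
3 | 3-chloro-3-methylbut-1-yne | CC(C)(Cl)C#C | starting material
4 | 1-[(2-methylbut-3-yn-2-yl)oxy]-3,5-bis(triisopropylsilyloxy)benzene | C#CC(C)(C)Oc1cc(O[Si](C(C)C)(C(C)C)C(C)C)cc(O[Si](C(C)C)(C(C)C)C(C)C)c1 | intermediate
5 | 1-[(2-methylbut-3-en-2-yl)oxy]-3,5-bis(triisopropylsilyloxy)benzene (formed in the flask, not isolated) | C=CC(C)(C)Oc1cc(O[Si](C(C)C)(C(C)C)C(C)C)cc(O[Si](C(C)C)(C(C)C)C(C)C)c1 | intermediate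
6 | 2-(3-methylbut-2-en-1-yl)-3,5-bis(triisopropylsilyloxy)phenol | CC(C)=CCc1c(O)cc(O[Si](C(C)C)(C(C)C)C(C)C)cc1O[Si](C(C)C)(C(C)C)C(C)C | intermediate
7 | 2-hydroxy-3-(3-methylbut-2-en-1-yl)-4,6-bis(triisopropylsilyloxy)benzaldehyde | O=Cc1c(O)c(CC=C(C)C)c(O[Si](C(C)C)(C(C)C)C(C)C)cc1O[Si](C(C)C)(C(C)C)C(C)C | intermediate
8 | 4-hydroxy-2-methoxybenzaldehyde | COc1cc(O)ccc1C=O | starting material
9 | prenyl bromide (1-bromo-3-methylbut-2-ene) | CC(C)=CCBr | starting material
10 | 2-methoxy-4-[(3-methylbut-2-en-1-yl)oxy]benzaldehyde | COc1cc(OCC=C(C)C)ccc1C=O | intermediate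
11 | 4-hydroxy-2-methoxy-5-(2-methylbut-3-en-2-yl)benzaldehyde | COc1cc(O)c(C(C)(C)C=C)cc1C=O | intermediate
12 | 4-(tert-butyldimethylsilyloxy)-2-methoxy-5-(2-methylbut-3-en-2-yl)benzaldehyde | COc1cc(O[Si](C)(C)C(C)(C)C)c(C(C)(C)C=C)cc1C=O | intermediate
13 | [4-(tert-butyldimethylsilyloxy)-2-methoxy-5-(2-methylbut-3-en-2-yl)phenyl]methanol | COc1cc(O[Si](C)(C)C(C)(C)C)c(C(C)(C)C=C)cc1CO | intermediate
14 | 2-{[4-(tert-butyldimethylsilyloxy)-2-methoxy-5-(2-methylbut-3-en-2-yl)phenyl]methoxy}-3-(3-methylbut-2-en-1-yl)-4,6-bis(triisopropylsilyloxy)benzaldehyde | O=Cc1c(OCc2cc(C(C)(C)C=C)c(O[Si](C)(C)C(C)(C)C)cc2OC)c(CC=C(C)C)c(O[Si](C(C)C)(C(C)C)C(C)C)cc1O[Si](C(C)C)(C(C)C)C(C)C | intermediate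
15 | 2-{[4-(tert-butyldimethylsilyloxy)-2-methoxy-5-(2-methylbut-3-en-2-yl)phenyl]methoxy}-3-(3-methylbut-2-en-1-yl)-4,6-bis(triisopropylsilyloxy)benzoic acid | OC(=O)c1c(OCc2cc(C(C)(C)C=C)c(O[Si](C)(C)C(C)(C)C)cc2OC)c(CC=C(C)C)c(O[Si](C(C)C)(C(C)C)C(C)C)cc1O[Si](C(C)C)(C(C)C)C(C)C | intermediate
16 | the benzoyl chloride of 15 (formed in the flask, not isolated) | ClC(=O)c1c(OCc2cc(C(C)(C)C=C)c(O[Si](C)(C)C(C)(C)C)cc2OC)c(CC=C(C)C)c(O[Si](C(C)C)(C(C)C)C(C)C)cc1O[Si](C(C)C)(C(C)C)C(C)C | intermediate
17 | 2-diazo-1-{2-{[4-(tert-butyldimethylsilyloxy)-2-methoxy-5-(2-methylbut-3-en-2-yl)phenyl]methoxy}-3-(3-methylbut-2-en-1-yl)-4,6-bis(triisopropylsilyloxy)phenyl}ethan-1-one | [N-]=[N+]=CC(=O)c1c(OCc2cc(C(C)(C)C=C)c(O[Si](C)(C)C(C)(C)C)cc2OC)c(CC=C(C)C)c(O[Si](C(C)C)(C(C)C)C(C)C)cc1O[Si](C(C)C)(C(C)C)C(C)C | intermediate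
18 | (2S)-2-[4-(tert-butyldimethylsilyloxy)-2-methoxy-5-(2-methylbut-3-en-2-yl)phenyl]-8-(3-methylbut-2-en-1-yl)-5,7-bis(triisopropylsilyloxy)-2,3-dihydro-4H-chromen-4-one | C=CC(C)(C)c1cc([C@@H]2CC(=O)c3c(O[Si](C(C)C)(C(C)C)C(C)C)cc(O[Si](C(C)C)(C(C)C)C(C)C)c(CC=C(C)C)c3O2)c(OC)cc1O[Si](C)(C)C(C)(C)C | intermediate
19 | (2S)-5,7-dihydroxy-2-[4-hydroxy-2-methoxy-5-(2-methylbut-3-en-2-yl)phenyl]-8-(3-methylbut-2-en-1-yl)-2,3-dihydro-4H-chromen-4-one (CNP0308136.1) | C=CC(C)(C)c1cc([C@@H]2CC(=O)c3c(O)cc(O)c(CC=C(C)C)c3O2)c(OC)cc1O | target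

Total step count: 13. Longest linear sequence: 9 steps (steps 1–4 and 9–13); the ring B branch (steps 5–8) joins at step 9.

Steps most likely to fail

Step 12. The carbenoid may be captured by the lone pair of O1 faster than it inserts, so that ylide formation and benzyl migration outrun the C–H insertion, or the catalyst may discriminate the two benzylic hydrogens poorly. Other ligand classes (a sulfonylprolinate such as Rh2(DOSP)4, a carboxamidate such as Rh2(MEPY)4, each of the handedness required for 2S) would be tried first. The fallback gives up the carbenoid and makes the same C2–C3 bond by an aldol reaction. It sets out from salicylaldehyde 7 and ring B aldehyde 12 and comes back at 18.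
- Addition of MeMgBr to 7 (THF, 0 °C) should give 1-[2-hydroxy-3-(3-methylbut-2-en-1-yl)-4,6-bis(triisopropylsilyloxy)phenyl]ethan-1-ol F1.
- MnO2 in CH2Cl2 should oxidise it to the 2'-hydroxyacetophenone F2.
- The dilithium phenoxide-enolate of F2 (LiN(SiMe3)2, THF, −78 °C) should add to 12 to give the β-hydroxy ketone F3.
- Intramolecular Mitsunobu etherification (PPh3, DIAD, THF) should close ring C to the racemic flavanone F4; any chalcone formed by elimination is cyclised with NaOAc in EtOH.
- Preparative chromatography on a chiral stationary phase then delivers the 2S enantiomer, which is 18.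

Step 6. At 200 °C the new ortho-allylphenol may isomerise further (abnormal Claisen rearrangement), close onto its own vinyl group to a dihydrobenzofuran, or lose the allyl unit. The fallback builds the quaternary benzylic carbon by cross-coupling. It sets out from 8 and comes back at 12, replacing steps 5 to 7.
- Bromination with NBS (MeCN, 0 °C) should go ortho to OH and para to OMe and give 5-bromo-4-hydroxy-2-methoxybenzaldehyde F5.
- Silylation (TBSCl, imidazole, DMF) gives the silyl ether F6.
- A γ-selective Suzuki–Miyaura coupling of F6 with 3-methylbut-2-enylboronic acid pinacol ester (Pd(OAc)2 with a biarylphosphine ligand chosen for branched selectivity, K3PO4, THF/H2O, 40 °C) should transfer the allyl unit through its tertiary carbon and give 12.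

Step 11. The carbonyl group of 16 is flanked by two ortho substituents, so acylation of diazomethane may be slow and decomposition of the acid chloride may compete. The fallback makes the diazo ketone by diazo transfer and not by acylation. It sets out from aldehyde 14 and comes back at 17, replacing steps 10 and 11.
- MeMgBr (THF, 0 °C) should give the secondary alcohol F7.
- Dess–Martin periodinane (CH2Cl2, NaHCO3) should give the methyl ketone F8.
- Detrifluoroacetylative diazo transfer follows: LiN(SiMe3)2, THF, −78 °C, then CF3CO2CH2CF3 gives the trifluoroacetyl diketone F9, which is not isolated; MsN3, Et3N, H2O, MeCN, rt then gives 17. No ester is present that the enolate could attack.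

Further compounds
F1 | step 12 | 1-[2-hydroxy-3-(3-methylbut-2-en-1-yl)-4,6-bis(triisopropylsilyloxy)phenyl]ethan-1-ol (racemic) | CC(O)c1c(O)c(CC=C(C)C)c(O[Si](C(C)C)(C(C)C)C(C)C)cc1O[Si](C(C)C)(C(C)C)C(C)C
F2 | step 12 | 1-[2-hydroxy-3-(3-methylbut-2-en-1-yl)-4,6-bis(triisopropylsilyloxy)phenyl]ethan-1-one | CC(=O)c1c(O)c(CC=C(C)C)c(O[Si](C(C)C)(C(C)C)C(C)C)cc1O[Si](C(C)C)(C(C)C)C(C)C
F3 | step 12 | 3-[4-(tert-butyldimethylsilyloxy)-2-methoxy-5-(2-methylbut-3-en-2-yl)phenyl]-3-hydroxy-1-[2-hydroxy-3-(3-methylbut-2-en-1-yl)-4,6-bis(triisopropylsilyloxy)phenyl]propan-1-one (racemic) | COc1cc(O[Si](C)(C)C(C)(C)C)c(C(C)(C)C=C)cc1C(O)CC(=O)c1c(O)c(CC=C(C)C)c(O[Si](C(C)C)(C(C)C)C(C)C)cc1O[Si](C(C)C)(C(C)C)C(C)C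
F4 | step 12 | racemic 2-[4-(tert-butyldimethylsilyloxy)-2-methoxy-5-(2-methylbut-3-en-2-yl)phenyl]-8-(3-methylbut-2-en-1-yl)-5,7-bis(triisopropylsilyloxy)-2,3-dihydro-4H-chromen-4-one | C=CC(C)(C)c1cc(C2CC(=O)c3c(O[Si](C(C)C)(C(C)C)C(C)C)cc(O[Si](C(C)C)(C(C)C)C(C)C)c(CC=C(C)C)c3O2)c(OC)cc1O[Si](C)(C)C(C)(C)C
F5 | step 6 | 5-bromo-4-hydroxy-2-methoxybenzaldehyde | COc1cc(O)c(Br)cc1C=O
F6 | step 6 | 5-bromo-4-(tert-butyldimethylsilyloxy)-2-methoxybenzaldehyde | COc1cc(O[Si](C)(C)C(C)(C)C)c(Br)cc1C=O
F7 | step 11 | 1-{2-{[4-(tert-butyldimethylsilyloxy)-2-methoxy-5-(2-methylbut-3-en-2-yl)phenyl]methoxy}-3-(3-methylbut-2-en-1-yl)-4,6-bis(triisopropylsilyloxy)phenyl}ethan-1-ol (racemic) | CC(O)c1c(OCc2cc(C(C)(C)C=C)c(O[Si](C)(C)C(C)(C)C)cc2OC)c(CC=C(C)C)c(O[Si](C(C)C)(C(C)C)C(C)C)cc1O[Si](C(C)C)(C(C)C)C(C)C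
F8 | step 11 | 1-{2-{[4-(tert-butyldimethylsilyloxy)-2-methoxy-5-(2-methylbut-3-en-2-yl)phenyl]methoxy}-3-(3-methylbut-2-en-1-yl)-4,6-bis(triisopropylsilyloxy)phenyl}ethan-1-one | CC(=O)c1c(OCc2cc(C(C)(C)C=C)c(O[Si](C)(C)C(C)(C)C)cc2OC)c(CC=C(C)C)c(O[Si](C(C)C)(C(C)C)C(C)C)cc1O[Si](C(C)C)(C(C)C)C(C)C
F9 | step 11 | 4,4,4-trifluoro-1-{2-{[4-(tert-butyldimethylsilyloxy)-2-methoxy-5-(2-methylbut-3-en-2-yl)phenyl]methoxy}-3-(3-methylbut-2-en-1-yl)-4,6-bis(triisopropylsilyloxy)phenyl}butane-1,3-dione (not isolated) | O=C(CC(=O)C(F)(F)F)c1c(OCc2cc(C(C)(C)C=C)c(O[Si](C)(C)C(C)(C)C)cc2OC)c(CC=C(C)C)c(O[Si](C(C)C)(C(C)C)C(C)C)cc1O[Si](C(C)C)(C(C)C)C(C)C
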